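**Plan**

- Cuts, in retrosynthetic order: the six O-benzyl groups; the aryl–aryl bond from flavone C3 to flavan C8 (Suzuki–Miyaura, 3-iodoflavone plus flavan-8-boronate); in the flavan, O1–C2 and C3–C4 together (ortho-quinone methide plus 4-(benzyloxy)styrene); C4–C4a (formaldehyde plus 3,5-bis(benzyloxy)phenol).
- Enabling feature: flavan ring A is a phloroglucinol whose oxygen O1 on C8a stands ortho to the benzylic carbon C4 on C4a. This is the latent oxa-diene O1=C8a–C4a=C4 of an ortho-quinone methide, made easy to ionise by the C5 and C7 ether oxygens. C2–C3 with its 4-oxygenated aryl group is an electron-rich styrene.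
- Forward order: ring A is bought as phenol 1 and gains C4 by ortho-formylation and reduction; ring C of the flavan closes in the cycloaddition; C8 is brominated and borylated. The flavone rings are bought as apigenin, benzylated and iodinated at C3. The halves are coupled and all benzyl groups removed.
- Stereochemistry: the only stereocentre, C2 (S), is set in the cycloaddition by a chiral Brønsted acid (catalyst control) and no later step touches it.

Key step: step 4

Assumption: the flavone C3–flavan C8 bond carries four ortho substituents, but the target defines no axial configuration, so rotamers about it are treated as one equilibrating compound.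

**Route**

Step 1
Reactants: 1 3,5-bis(benzyloxy)phenol
Product: 2 2-hydroxy-4,6-bis(benzyloxy)benzaldehyde
Conditions: MgCl2, Et3N, (CH2O)n, MeCN, reflux; 1 M HCl work-up
Reagents that add atoms: paraformaldehyde (source of formaldehyde), C=O
Why: Magnesium-phenoxide-directed ortho-formylation (Casnati–Skattebøl) delivers formaldehyde only ortho to the free OH through a six-membered chelate, a second equivalent of formaldehyde takes up hydride, and the chelated aldehyde is deactivated towards a second formylation.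

Step 2
Reactants: 2 2-hydroxy-4,6-bis(benzyloxy)benzaldehyde
Product: 3 3,5-bis(benzyloxy)-2-(hydroxymethyl)phenol
Conditions: NaBH4, THF/MeOH, 0 °C; pH 7 buffer work-up, used at once
Reagents that add atoms: none
Why: Hydride reduction of the aldehyde with NaBH4, kept cold and worked up at neutral pH because this electron-rich salicyl alcohol ionises easily.

Step 3
Reactants: 4 4-(benzyloxy)benzaldehyde
Product: 5 1-(benzyloxy)-4-ethenylbenzene (4-(benzyloxy)styrene)
Conditions: Ph3PCH3Br, KOtBu, THF, 0 °C to rt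
Reagents that add atoms: methyltriphenylphosphonium bromide, C[P+](c1ccccc1)(c1ccccc1)c1ccccc1.[Br-]
Why: Wittig methylenation of a non-enolisable aromatic aldehyde.

Step 4
Reactants: 3 3,5-bis(benzyloxy)-2-(hydroxymethyl)phenol, 5 1-(benzyloxy)-4-ethenylbenzene
Product: 7 (2S)-5,7-bis(benzyloxy)-2-[4-(benzyloxy)phenyl]chromane, via ortho-quinone methide 6 (not isolated)
Conditions: 3,3'-bis(2,4,6-triisopropylphenyl)-1,1'-binaphthyl-2,2'-diyl N-triflylphosphoramide (10 mol%, the enantiomer that delivers the (2S)-flavan), 5 (3 equiv), 5 Å MS, toluene, −40 °C, slow addition of 3; Et3N quench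
Reagents that add atoms: none
Why: Proposed new method: the chiral acid ionises the benzylic C–OH of 3 (the cation is stabilised by the ortho OH and the two benzyloxy donors of ring A) to give ortho-quinone methide 6 hydrogen-bonded or ion-paired to the chiral phosphoramidate, and styrene 5 adds in a concerted, strongly asynchronous inverse-electron-demand oxa-Diels–Alder reaction in which C3–C4 forms ahead of O1–C2. The closest known reaction type is the chiral phosphoric acid or N-triflylphosphoramide catalysed [4+2] cycloaddition of in situ generated, methide-substituted ortho-quinone methides with styrenes; new here is the unsubstituted methide carbon, so that the catalyst alone must fix C2. Ring C closes by the [4+2] cycloaddition across O1=C8a–C4a=C4 (in the stepwise limit, C–C bond formation followed by 6-exo-trig capture of the 4-(benzyloxy)benzyl cation by the phenol oxygen). C2 is set by catalyst control: the anion bound at O1 should shield one face of the planar oxa-diene with a triisopropylphenyl wall while the aryl group of 5 lies endo on the open face, giving (2S) with the appropriate catalyst enantiomer, which is chosen by trial. Regiochemistry (2-aryl, not 3-aryl) follows from polarity, the nucleophilic terminal CH2 of 5 bonding to the electrophilic methide carbon, and since only one phenol oxygen is free the quinone methide can form in one way only. The competing self-condensation of 6 at its free ring positions and cationic oligomerisation of 5 should be held back by slow addition of 3 to excess 5 at low temperature.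

Step 5
Reactants: 7 (2S)-5,7-bis(benzyloxy)-2-[4-(benzyloxy)phenyl]chromane
Product: 8 (2S)-8-bromo-5,7-bis(benzyloxy)-2-[4-(benzyloxy)phenyl]chromane
Conditions: NBS (1.0 equiv), CH2Cl2, −78 to 0 °C, dark
Reagents that add atoms: N-bromosuccinimide, O=C1CCC(=O)N1Br
Why: Electrophilic aromatic bromination; C6 and C8 are each flanked by two oxygens, but C8, between the ring oxygen O1 and one benzyloxy group, is the less hindered site, as is usual for O-benzylated flavans.

Step 6
Reactants: 8 (2S)-8-bromo-5,7-bis(benzyloxy)-2-[4-(benzyloxy)phenyl]chromane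
Product: 10 (2S)-5,7-bis(benzyloxy)-2-[4-(benzyloxy)phenyl]-8-(4,4,5,5-tetramethyl-1,3,2-dioxaborolan-2-yl)chromane, via 8-lithioflavan 9 (not isolated)
Conditions: n-BuLi, THF, −78 °C; then iPrOBpin, −78 °C to rt
Reagents that add atoms: 2-isopropoxy-4,4,5,5-tetramethyl-1,3,2-dioxaborolane, CC(C)OB1OC(C)(C)C(C)(C)O1
Why: Bromine–lithium exchange at −78 °C is faster than deprotonation at the benzylic C2–H or the benzyl ethers, and the aryllithium is trapped by the borate ester (lithiation–borylation).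

Step 7
Reactants: 11 apigenin (5,7-dihydroxy-2-(4-hydroxyphenyl)-4H-chromen-4-one)
Product: 12 5,7-bis(benzyloxy)-2-[4-(benzyloxy)phenyl]-4H-chromen-4-one
Conditions: BnBr, Cs2CO3, Bu4NI (cat.), DMF, 70 °C
Reagents that add atoms: benzyl bromide, BrCc1ccccc1
Why: Williamson etherification of all three phenols, with forcing conditions to alkylate the hydrogen-bonded 5-OH.

Step 8
Reactants: 12 5,7-bis(benzyloxy)-2-[4-(benzyloxy)phenyl]-4H-chromen-4-one
Product: 14 5,7-bis(benzyloxy)-2-[4-(benzyloxy)phenyl]-3-iodo-4H-chromen-4-one, via 3-lithioflavone 13 (not isolated)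
Conditions: LiN(iPr)2 (LDA), THF, −78 °C; then I2, −78 °C to rt
Reagents that add atoms: iodine, II
Why: Deprotonation of the flavone at C3 by LDA (the only acidic sp2 C–H, flanked by the C4 carbonyl and the enol ether) and iodine quench of the vinyllithium.

Step 9
Reactants: 10 (2S)-5,7-bis(benzyloxy)-2-[4-(benzyloxy)phenyl]-8-(4,4,5,5-tetramethyl-1,3,2-dioxaborolan-2-yl)chromane, 14 5,7-bis(benzyloxy)-2-[4-(benzyloxy)phenyl]-3-iodo-4H-chromen-4-one
Product: 15 3-[(2S)-5,7-bis(benzyloxy)-2-[4-(benzyloxy)phenyl]chroman-8-yl]-5,7-bis(benzyloxy)-2-[4-(benzyloxy)phenyl]-4H-chromen-4-one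
Conditions: Pd(OAc)2 (10 mol%), SPhos (20 mol%), K3PO4, toluene/H2O, 100 °C
Reagents that add atoms: none
Why: Suzuki–Miyaura coupling in which the bulky, electron-rich dialkylbiarylphosphine SPhos supports oxidative addition to the hindered iodide and reductive elimination to the tetra-ortho-substituted aryl–aryl bond; C2 is not involved.

Step 10
Reactants: 15 3-[(2S)-5,7-bis(benzyloxy)-2-[4-(benzyloxy)phenyl]chroman-8-yl]-5,7-bis(benzyloxy)-2-[4-(benzyloxy)phenyl]-4H-chromen-4-one
Product: 16 daphnodorin D2, 3-[(2S)-5,7-dihydroxy-2-(4-hydroxyphenyl)chroman-8-yl]-5,7-dihydroxy-2-(4-hydroxyphenyl)-4H-chromen-4-one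
Conditions: H2 (1 atm), Pd(OH)2/C, THF/MeOH, rt
Reagents that add atoms: none
Why: Hydrogenolysis of six benzyl ethers; the tetrasubstituted vinylogous-ester C2=C3 of the flavone and the cyclic benzylic C2–O1 bond of the flavan react much more slowly, so C2 should keep its configuration.

**Compound list**

1 | 3,5-bis(benzyloxy)phenol | Oc1cc(OCc2ccccc2)cc(OCc2ccccc2)c1 | starting material
2 | 2-hydroxy-4,6-bis(benzyloxy)benzaldehyde | O=Cc1c(O)cc(OCc2ccccc2)cc1OCc1ccccc1 | intermediate
3 | 3,5-bis(benzyloxy)-2-(hydroxymethyl)phenol | OCc1c(O)cc(OCc2ccccc2)cc1OCc1ccccc1 | intermediate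
4 | 4-(benzyloxy)benzaldehyde | O=Cc1ccc(OCc2ccccc2)cc1 | starting material
5 | 1-(benzyloxy)-4-ethenylbenzene | C=Cc1ccc(OCc2ccccc2)cc1 | intermediate
6 | 3,5-bis(benzyloxy)-6-methylidenecyclohexa-2,4-dien-1-one (ortho-quinone methide) | C=C1C(=O)C=C(OCc2ccccc2)C=C1OCc1ccccc1 | intermediate
7 | (2S)-5,7-bis(benzyloxy)-2-[4-(benzyloxy)phenyl]chromane | c1(OCc2ccccc2)cc(OCc2ccccc2)c2c(c1)O[C@H](c1ccc(OCc3ccccc3)cc1)CC2 | intermediate
8 | (2S)-8-bromo-5,7-bis(benzyloxy)-2-[4-(benzyloxy)phenyl]chromane | c1(OCc2ccccc2)cc(OCc2ccccc2)c2c(c1Br)O[C@H](c1ccc(OCc3ccccc3)cc1)CC2 | intermediate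
9 | (2S)-5,7-bis(benzyloxy)-2-[4-(benzyloxy)phenyl]chroman-8-yllithium | [Li]c1c(OCc2ccccc2)cc(OCc2ccccc2)c2c1O[C@H](c1ccc(OCc3ccccc3)cc1)CC2 | intermediate
10 | (2S)-5,7-bis(benzyloxy)-2-[4-(benzyloxy)phenyl]-8-(4,4,5,5-tetramethyl-1,3,2-dioxaborolan-2-yl)chromane | CC1(C)OB(OC1(C)C)c1c(OCc2ccccc2)cc(OCc2ccccc2)c2c1O[C@H](c1ccc(OCc3ccccc3)cc1)CC2 | intermediate
11 | apigenin | O=c1cc(-c2ccc(O)cc2)oc2cc(O)cc(O)c12 | starting material
12 | 5,7-bis(benzyloxy)-2-[4-(benzyloxy)phenyl]-4H-chromen-4-one | O=c1cc(-c2ccc(OCc3ccccc3)cc2)oc2cc(OCc3ccccc3)cc(OCc3ccccc3)c12 | intermediate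
13 | 5,7-bis(benzyloxy)-2-[4-(benzyloxy)phenyl]-4-oxo-4H-chromen-3-yllithium | O=c1c([Li])c(-c2ccc(OCc3ccccc3)cc2)oc2cc(OCc3ccccc3)cc(OCc3ccccc3)c12 | intermediate
14 | 5,7-bis(benzyloxy)-2-[4-(benzyloxy)phenyl]-3-iodo-4H-chromen-4-one | O=c1c(I)c(-c2ccc(OCc3ccccc3)cc2)oc2cc(OCc3ccccc3)cc(OCc3ccccc3)c12 | intermediate
15 | 3-[(2S)-5,7-bis(benzyloxy)-2-[4-(benzyloxy)phenyl]chroman-8-yl]-5,7-bis(benzyloxy)-2-[4-(benzyloxy)phenyl]-4H-chromen-4-one | O=c1c(-c2c(OCc3ccccc3)cc(OCc3ccccc3)c3c2O[C@H](c2ccc(OCc4ccccc4)cc2)CC3)c(-c2ccc(OCc3ccccc3)cc2)oc2cc(OCc3ccccc3)cc(OCc3ccccc3)c12 | intermediate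
16 | daphnodorin D2 | O=c1c(-c2c(O)cc(O)c3c2O[C@H](c2ccc(O)cc2)CC3)c(-c2ccc(O)cc2)oc2cc(O)cc(O)c12 | target

**Step count and risks**

Total step count: 10. Longest linear sequence: 7 steps (steps 1, 2, 4, 5, 6, 9, 10).

Steps most likely to fail:

1. Step 4 (Proposed new method). The risks are poor facial discrimination at an unsubstituted methide carbon, erosion of enantiopurity by acid-induced reversible ionisation at C2, and self-condensation of the quinone methide. The fallback uses known chemistry, sets out from aldehyde 2 and returns at flavan 7.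
   - Claisen–Schmidt condensation of 2 with commercial 4'-(benzyloxy)acetophenone (KOH, EtOH) should give (E)-1-[4-(benzyloxy)phenyl]-3-[2-hydroxy-4,6-bis(benzyloxy)phenyl]prop-2-en-1-one F1.
   - Hydrogenation of the enone C=C only (H2, RhCl(PPh3)3, benzene/EtOH, benzyl ethers untouched) should give 1-[4-(benzyloxy)phenyl]-3-[2-hydroxy-4,6-bis(benzyloxy)phenyl]propan-1-one F2.
   - Asymmetric transfer hydrogenation of the aryl ketone (RuCl(p-cymene)[(R,R)-TsDPEN], HCO2H/Et3N) should give (1R)-1-[4-(benzyloxy)phenyl]-3-[2-hydroxy-4,6-bis(benzyloxy)phenyl]propan-1-ol F3.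
   - Mitsunobu cyclisation (PPh3, DIAD, THF, 0 °C) closes O1–C2 with inversion and should return (2S)-flavan 7.

2. Step 9. The risks are slow transmetalation of the doubly ortho-oxygenated boronate with competing protodeboronation, and slow reductive elimination to the tetra-ortho-substituted bond. The fallback sets out from bromide 8 (step 6 is bypassed) and returns at 15; it builds the flavone ring around a much less hindered aryl–CH2 bond.
   - Commercial 2',4',6'-trihydroxyacetophenone would be dibenzylated (BnBr, K2CO3, acetone; the chelated OH stays free) to 1-[2-hydroxy-4,6-bis(benzyloxy)phenyl]ethanone F4.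
   - Protection (MOMCl, iPr2NEt, CH2Cl2) would give 1-[2,4-bis(benzyloxy)-6-(methoxymethoxy)phenyl]ethanone F5.
   - Palladium-catalysed ketone α-arylation of F5 with 8 (Pd(OAc)2, XPhos, NaOtBu, toluene, 80 °C) should give 1-[2,4-bis(benzyloxy)-6-(methoxymethoxy)phenyl]-2-[(2S)-5,7-bis(benzyloxy)-2-[4-(benzyloxy)phenyl]chroman-8-yl]ethanone F6.
   - Mild acid (HCl, MeOH/THF, 40 °C) should free the phenol to give 1-[2,4-bis(benzyloxy)-6-hydroxyphenyl]-2-[(2S)-5,7-bis(benzyloxy)-2-[4-(benzyloxy)phenyl]chroman-8-yl]ethanone F7.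
   - Heating F7 with 4-(benzyloxy)benzoyl chloride and K2CO3 in acetone (O-acylation, Baker–Venkataraman acyl shift, cyclodehydration) should give 15.

3. Step 5. The risks are bromination at C6 in place of C8, or double bromination. The fallback places the bromine before ring C exists, where a free phenol directs it; it sets out from phenol 1 and returns at bromide 8.
   - Amine-mediated ortho-bromination (NBS, iPr2NH (cat.), CH2Cl2, −78 °C) should give 2-bromo-3,5-bis(benzyloxy)phenol F8.
   - Formylation under the conditions of step 1 should give 3-bromo-2-hydroxy-4,6-bis(benzyloxy)benzaldehyde F9.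
   - Reduction under the conditions of step 2 should give 2-bromo-3,5-bis(benzyloxy)-6-(hydroxymethyl)phenol F10.
   - Cycloaddition with 5 under the conditions of step 4, through 2-bromo-3,5-bis(benzyloxy)-6-methylidenecyclohexa-2,4-dien-1-one F11, should give 8 directly.

**Further compounds**

F1 | step 4 | (E)-1-[4-(benzyloxy)phenyl]-3-[2-hydroxy-4,6-bis(benzyloxy)phenyl]prop-2-en-1-one | O=C(/C=C/c1c(O)cc(OCc2ccccc2)cc1OCc1ccccc1)c1ccc(OCc2ccccc2)cc1
F2 | step 4 | 1-[4-(benzyloxy)phenyl]-3-[2-hydroxy-4,6-bis(benzyloxy)phenyl]propan-1-one | O=C(CCc1c(O)cc(OCc2ccccc2)cc1OCc1ccccc1)c1ccc(OCc2ccccc2)cc1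
F3 | step 4 | (1R)-1-[4-(benzyloxy)phenyl]-3-[2-hydroxy-4,6-bis(benzyloxy)phenyl]propan-1-ol | O[C@H](CCc1c(O)cc(OCc2ccccc2)cc1OCc1ccccc1)c1ccc(OCc2ccccc2)cc1
F4 | step 9 | 1-[2-hydroxy-4,6-bis(benzyloxy)phenyl]ethanone | CC(=O)c1c(O)cc(OCc2ccccc2)cc1OCc1ccccc1
F5 | step 9 | 1-[2,4-bis(benzyloxy)-6-(methoxymethoxy)phenyl]ethanone | CC(=O)c1c(OCOC)cc(OCc2ccccc2)cc1OCc1ccccc1
F6 | step 9 | 1-[2,4-bis(benzyloxy)-6-(methoxymethoxy)phenyl]-2-[(2S)-5,7-bis(benzyloxy)-2-[4-(benzyloxy)phenyl]chroman-8-yl]ethanone | O=C(Cc1c(OCc2ccccc2)cc(OCc2ccccc2)c2c1O[C@H](c1ccc(OCc3ccccc3)cc1)CC2)c1c(OCOC)cc(OCc2ccccc2)cc1OCc1ccccc1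
F7 | step 9 | 1-[2,4-bis(benzyloxy)-6-hydroxyphenyl]-2-[(2S)-5,7-bis(benzyloxy)-2-[4-(benzyloxy)phenyl]chroman-8-yl]ethanone | O=C(Cc1c(OCc2ccccc2)cc(OCc2ccccc2)c2c1O[C@H](c1ccc(OCc3ccccc3)cc1)CC2)c1c(O)cc(OCc2ccccc2)cc1OCc1ccccc1
F8 | step 5 | 2-bromo-3,5-bis(benzyloxy)phenol | Oc1cc(OCc2ccccc2)cc(OCc2ccccc2)c1Br
F9 | step 5 | 3-bromo-2-hydroxy-4,6-bis(benzyloxy)benzaldehyde | O=Cc1c(O)c(Br)c(OCc2ccccc2)cc1OCc1ccccc1
F10 | step 5 | 2-bromo-3,5-bis(benzyloxy)-6-(hydroxymethyl)phenol | OCc1c(O)c(Br)c(OCc2ccccc2)cc1OCc1ccccc1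
F11 | step 5 | 2-bromo-3,5-bis(benzyloxy)-6-methylidenecyclohexa-2,4-dien-1-one | C=C1C(=O)C(Br)=C(OCc2ccccc2)C=C1OCc1ccccc1
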